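Ring A, a hexasubstituted benzene, is cut into a cyclobutenone and an ynol ether (Danheiser benzannulation). Its contiguous carbons C(OH)–C(CH3)–C(OCH3), flanked by the bridge-bearing carbon and the only CH, are the imprint of 1-methoxypropyne inserted into a vinylketene. In one operation the key step closes ring A, forms the C(OH)–C(CH3) and C(OCH3)–CH bonds, differentiates the three ring A oxygens (OH, OMe, OBn) and leaves a single free carbon for the isovaleryl group. Its precursor is a racemic 3-benzyloxycyclobut-2-enone whose C4 already carries the bridging CH2 and the fully substituted, benzyl-protected ring B.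

Key step: step 9

Remark: cyclobutenone 19 is used as the racemate, because its only stereocentre (C4) becomes an aromatic carbon in step 9; the target has no stereocentre. Ar = 2,6-bis(benzyloxy)-4-methoxy-3-methyl-5-(2-methylpropanoyl)phenyl (protected ring B).

Step 1
Reactants: 1 2-methylphloroglucinol
Product: 3 2,4,6-trihydroxy-3-methylbenzaldehyde, via aryl iminium chloride 2 (not isolated)
Conditions: POCl3, DMF, EtOAc, 0 °C to rt; then H2O, 50 °C
Reagents that add atoms: N,N-dimethylformamide, CN(C)C=O; water, O
Why: Vilsmeier–Haack formylation of a phloroglucinol; the two unsubstituted ring carbons of 1 are equivalent, so a single monoaldehyde should form, and the first formyl group deactivates the ring towards a second attack.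

Step 2
Reactants: 3 2,4,6-trihydroxy-3-methylbenzaldehyde
Product: 4 2,6-dihydroxy-4-methoxy-3-methylbenzaldehyde
Conditions: MeI (1.05 equiv), Li2CO3 (1.1 equiv), DMF, 40 °C
Reagents that add atoms: iodomethane, CI
Why: Williamson O-methylation under acidity control; the hydroxyl para to the formyl group is the most acidic (vinylogous carboxylic acid) and is not chelated to the carbonyl, so one equivalent of weak base and MeI should methylate it in preference to the two ortho hydroxyls, which places OMe para to the future bridge carbon.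

Step 3
Reactants: 4 2,6-dihydroxy-4-methoxy-3-methylbenzaldehyde; 5 isobutyryl chloride
Product: 6 2,6-dihydroxy-4-methoxy-3-methyl-5-(2-methylpropanoyl)benzaldehyde
Conditions: TiCl4 (3 equiv), ClCH2CH2Cl, 0 to 60 °C; then 1 M HCl
Reagents that add atoms: none
Why: Friedel–Crafts acylation directed by the neighbouring titanium phenoxide; only one ring carbon is unsubstituted and it is ortho or para to all three oxygen donors, and the moderate conditions should spare the methyl ether.

Step 4
Reactants: 6 2,6-dihydroxy-4-methoxy-3-methyl-5-(2-methylpropanoyl)benzaldehyde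
Product: 7 2,6-bis(benzyloxy)-4-methoxy-3-methyl-5-(2-methylpropanoyl)benzaldehyde
Conditions: BnBr (3 equiv), K2CO3, DMF, 60 °C
Reagents that add atoms: benzyl bromide, BrCc1ccccc1
Why: Williamson etherification; both remaining phenols are chelated to carbonyl groups but should alkylate on oxygen with excess benzyl bromide in warm DMF, the ring being fully substituted.

Step 5
Reactants: 7 2,6-bis(benzyloxy)-4-methoxy-3-methyl-5-(2-methylpropanoyl)benzaldehyde; 8 Meldrum's acid
Product: 11 3-[2,6-bis(benzyloxy)-4-methoxy-3-methyl-5-(2-methylpropanoyl)phenyl]propanoic acid, via arylidene Meldrum's acid 9 (not isolated), via arylmethyl Meldrum's acid 10 (not isolated)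
Conditions: HCO2H/Et3N (5:2), 95 °C
Reagents that add atoms: none
Why: Reductive Knoevenagel homologation; condensation gives 9, formate delivers hydride to this strongly electrophilic alkylidene to give 10, and hydrolysis with decarboxylation in the same hot medium gives the acid, while the hindered aryl ketone and the benzyl ethers are inert to formate without a hydrogenation catalyst.

Step 6
Reactants: 12 benzyl alcohol; 13 trichloroethylene
Product: 16 benzyloxyacetylene, via benzyl dichlorovinyl ether 14 (not isolated), via lithium benzyloxyacetylide 15 (not isolated)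
Conditions: KH, THF, 0 °C; 13, -50 °C to rt; n-BuLi (2.4 equiv), -78 °C; H2O, -78 to 0 °C; product kept cold
Reagents that add atoms: none
Why: Ynol ether synthesis from trichloroethylene; potassium benzyloxide adds to dichloroacetylene formed in situ to give 14, two equivalents of n-BuLi effect dehydrochlorination and lithium–chlorine exchange to 15, and protonation is done cold because benzyl alkynyl ethers undergo [3,3]-sigmatropic rearrangement on warming.

Step 7
Reactants: 11 3-[2,6-bis(benzyloxy)-4-methoxy-3-methyl-5-(2-methylpropanoyl)phenyl]propanoic acid; 16 benzyloxyacetylene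
Product: 19 racemic 3-(benzyloxy)-4-{[2,6-bis(benzyloxy)-4-methoxy-3-methyl-5-(2-methylpropanoyl)phenyl]methyl}cyclobut-2-en-1-one, via acid chloride 17 (not isolated), via aldoketene 18 (not isolated)
Conditions: (COCl)2, cat. DMF, CH2Cl2, 0 °C to rt, evaporate; then 16 (3 equiv), Et3N, CH2Cl2, slow addition of 17, 0 °C to rt
Reagents that add atoms: none
Why: Ketene–alkyne [2+2] cycloaddition; Et3N dehydrochlorinates 17 to 18, whose carbonyl carbon is attacked by the unsubstituted, nucleophilic carbon of the ynol ether, so OBn is placed at C3 and the ring B benzyl group at C4, the new C4 stereocentre forms as a racemate that step 9 erases, and slow addition to excess 16 limits ketene dimerisation.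

Step 8
Reactants: 20 chloroacetaldehyde dimethyl acetal
Product: 22 1-methoxypropyne, via sodium methoxyacetylide 21 (not isolated)
Conditions: NaNH2 (3 equiv), liquid NH3, -33 °C; then MeI; evaporation of NH3, distillation
Reagents that add atoms: iodomethane, CI
Why: Double elimination and acetylide alkylation, the standard entry to 1-alkoxy-1-alkynes; NaNH2 removes methanol and HCl from 20 and deprotonates the methoxyacetylene, MeI methylates the acetylide carbon, and the methyl ynol ether has no β-hydrogen, so it cannot fragment by retro-ene reaction in step 9.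

Step 9
Reactants: 19 racemic 3-(benzyloxy)-4-(Ar-methyl)cyclobut-2-en-1-one; 22 1-methoxypropyne
Product: 27 1-[2,4-bis(benzyloxy)-3-{[6-(benzyloxy)-2-hydroxy-4-methoxy-3-methylphenyl]methyl}-6-methoxy-5-methylphenyl]-2-methylpropan-1-one, via vinylketene 23 (not isolated), via alkenylcyclobutenone 24 (not isolated), via dienylketene 25 (not isolated), via cyclohexadienone 26 (not isolated)
Conditions: 22 (3 equiv), toluene, sealed tube, 80 °C then 140 °C; then K2CO3, MeOH, rt
Reagents that add atoms: none
Why: Thermal four-electron conrotatory opening of 19 gives vinylketene 23, whose ketene C=C adds the ynol ether in a [2+2] cycloaddition to give 24; reversible opening of 24 to dienylketene 25, six-electron electrocyclisation to dienone 26 and tautomerisation give phenol 27. This is a Danheiser benzannulation with an alkoxyalkyne as ketenophile, the reaction type that converts cyclobutenones into resorcinol monoethers. Ring A is closed by the 6π electrocyclisation, which joins the ketene carbon to the carbon bearing the ring B benzyl group, while the C(OH)–C(CH3) and C(OCH3)–CH bonds come from the [2+2] step. No stereocentre results, since the racemic C4 of 19 becomes an aromatic carbon. The regiochemistry is secured by the polarisation of the ynol ether, whose methyl-bearing carbon is the nucleophilic terminus and bonds to the electrophilic ketene carbonyl carbon, so OMe ends up meta to the new OH and next to the only ring CH; outward rotation of the C4 substituent in the first ring opening keeps the benzylic CH2 away from the ketene and should suppress a 1,5-hydrogen shift. The brief K2CO3/MeOH treatment returns any phenol that has been acylated by 23.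

Step 10
Reactants: 27 ring A phenol; 28 isovaleryl chloride
Product: 29 1-[2-(benzyloxy)-3-{[2,6-bis(benzyloxy)-4-methoxy-3-methyl-5-(2-methylpropanoyl)phenyl]methyl}-4-hydroxy-6-methoxy-5-methylphenyl]-3-methylbutan-1-one
Conditions: TiCl4 (2.2 equiv), CH2Cl2, -78 to -20 °C; aq. NaHCO3
Reagents that add atoms: none
Why: Friedel–Crafts acylation; the only unsubstituted carbon of ring A lies para to the hydroxyl and between the OMe and OBn groups, ring B is fully substituted, and the low temperature should spare the benzyl ethers and the methylene bridge, partial loss of a benzyl ether converging on the same product in step 11.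

Step 11
Reactants: 29 tribenzyl ether of the target
Product: 30 1-[3-[[2,6-dihydroxy-4-methoxy-3-methyl-5-(2-methylpropanoyl)phenyl]methyl]-2,4-dihydroxy-6-methoxy-5-methylphenyl]-3-methylbutan-1-one
Conditions: H2 (1 atm), 10% Pd/C, EtOAc, rt
Reagents that add atoms: none
Why: Catalytic hydrogenolysis of the three benzyl aryl ethers; the chelated aryl ketones, the methyl ethers and the diarylmethane C–C bonds should not be affected under these mild conditions.

Compound list
1 | 2-methylphloroglucinol (2-methylbenzene-1,3,5-triol) | Cc1c(O)cc(O)cc1O | starting material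
2 | dimethyl[(2,4,6-trihydroxy-3-methylphenyl)methylidene]ammonium chloride | C[N+](C)=Cc1c(O)cc(O)c(C)c1O.[Cl-] | intermediate
3 | 2,4,6-trihydroxy-3-methylbenzaldehyde | O=Cc1c(O)c(C)c(O)cc1O | intermediate
4 | 2,6-dihydroxy-4-methoxy-3-methylbenzaldehyde | O=Cc1c(O)c(C)c(OC)cc1O | intermediate
5 | isobutyryl chloride | CC(C)C(Cl)=O | starting material
6 | 2,6-dihydroxy-4-methoxy-3-methyl-5-(2-methylpropanoyl)benzaldehyde | O=Cc1c(O)c(C)c(OC)c(C(=O)C(C)C)c1O | intermediate
7 | 2,6-bis(benzyloxy)-4-methoxy-3-methyl-5-(2-methylpropanoyl)benzaldehyde | O=Cc1c(OCc2ccccc2)c(C)c(OC)c(C(=O)C(C)C)c1OCc1ccccc1 | intermediate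
8 | Meldrum's acid (2,2-dimethyl-1,3-dioxane-4,6-dione) | CC1(C)OC(=O)CC(=O)O1 | starting material
9 | 5-(Ar-methylidene)-2,2-dimethyl-1,3-dioxane-4,6-dione | CC1(C)OC(=O)C(=Cc2c(OCc3ccccc3)c(C)c(OC)c(C(=O)C(C)C)c2OCc2ccccc2)C(=O)O1 | intermediate
10 | 5-(Ar-methyl)-2,2-dimethyl-1,3-dioxane-4,6-dione | CC1(C)OC(=O)C(Cc2c(OCc3ccccc3)c(C)c(OC)c(C(=O)C(C)C)c2OCc2ccccc2)C(=O)O1 | intermediate
11 | 3-[2,6-bis(benzyloxy)-4-methoxy-3-methyl-5-(2-methylpropanoyl)phenyl]propanoic acid | OC(=O)CCc1c(OCc2ccccc2)c(C)c(OC)c(C(=O)C(C)C)c1OCc1ccccc1 | intermediate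
12 | benzyl alcohol | OCc1ccccc1 | starting material
13 | trichloroethylene | ClC=C(Cl)Cl | starting material
14 | benzyl (E)-1,2-dichlorovinyl ether | Cl/C=C(/Cl)OCc1ccccc1 | intermediate
15 | lithium benzyloxyacetylide | [Li]C#COCc1ccccc1 | intermediate
16 | benzyloxyacetylene (benzyl ethynyl ether) | C#COCc1ccccc1 | intermediate
17 | 3-Ar-propanoyl chloride | ClC(=O)CCc1c(OCc2ccccc2)c(C)c(OC)c(C(=O)C(C)C)c1OCc1ccccc1 | intermediate
18 | 3-Ar-prop-1-en-1-one (aldoketene) | O=C=CCc1c(OCc2ccccc2)c(C)c(OC)c(C(=O)C(C)C)c1OCc1ccccc1 | intermediate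
19 | racemic 3-(benzyloxy)-4-(Ar-methyl)cyclobut-2-en-1-one | O=C1C=C(OCc2ccccc2)C1Cc1c(OCc2ccccc2)c(C)c(OC)c(C(=O)C(C)C)c1OCc1ccccc1 | intermediate
20 | chloroacetaldehyde dimethyl acetal (2-chloro-1,1-dimethoxyethane) | COC(CCl)OC | starting material
21 | sodium methoxyacetylide | COC#C[Na] | intermediate
22 | 1-methoxypropyne | CC#COC | intermediate
23 | 3-(benzyloxy)-5-Ar-penta-1,3-dien-1-one (vinylketene, CH2Ar trans to the ketene-bearing carbon) | O=C=C/C(OCc1ccccc1)=C/Cc1c(OCc2ccccc2)c(C)c(OC)c(C(=O)C(C)C)c1OCc1ccccc1 | intermediate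
24 | racemic 4-[1-(benzyloxy)-3-Ar-prop-1-enyl]-3-methoxy-2-methylcyclobut-2-en-1-one | O=C1C(C)=C(OC)C1/C(OCc1ccccc1)=C/Cc1c(OCc2ccccc2)c(C)c(OC)c(C(=O)C(C)C)c1OCc1ccccc1 | intermediate
25 | 5-(benzyloxy)-3-methoxy-2-methyl-7-Ar-hepta-1,3,5-trien-1-one (dienylketene, C2 and C5 cis on the C3=C4 bond) | O=C=C(C)/C(OC)=C\C(OCc1ccccc1)=C\Cc1c(OCc2ccccc2)c(C)c(OC)c(C(=O)C(C)C)c1OCc1ccccc1 | intermediate
26 | racemic 6-(Ar-methyl)-5-(benzyloxy)-3-methoxy-2-methylcyclohexa-2,4-dien-1-one | O=C1C(C)=C(OC)C=C(OCc2ccccc2)C1Cc1c(OCc2ccccc2)c(C)c(OC)c(C(=O)C(C)C)c1OCc1ccccc1 | intermediate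
27 | 1-[2,4-bis(benzyloxy)-3-{[6-(benzyloxy)-2-hydroxy-4-methoxy-3-methylphenyl]methyl}-6-methoxy-5-methylphenyl]-2-methylpropan-1-one | COc1cc(OCc2ccccc2)c(Cc2c(OCc3ccccc3)c(C)c(OC)c(C(=O)C(C)C)c2OCc2ccccc2)c(O)c1C | intermediate
28 | isovaleryl chloride (3-methylbutanoyl chloride) | CC(C)CC(Cl)=O | starting material
29 | 1-[2-(benzyloxy)-3-(Ar-methyl)-4-hydroxy-6-methoxy-5-methylphenyl]-3-methylbutan-1-one | COc1c(C(=O)CC(C)C)c(OCc2ccccc2)c(Cc2c(OCc3ccccc3)c(C)c(OC)c(C(=O)C(C)C)c2OCc2ccccc2)c(O)c1C | intermediate
30 | 1-[3-[[2,6-dihydroxy-4-methoxy-3-methyl-5-(2-methylpropanoyl)phenyl]methyl]-2,4-dihydroxy-6-methoxy-5-methylphenyl]-3-methylbutan-1-one | COc1c(C)c(O)c(Cc2c(O)c(C)c(OC)c(C(=O)C(C)C)c2O)c(O)c1C(=O)CC(C)C | target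

Total step count: 11 steps.
Longest linear sequence: 9 steps (steps 1, 2, 3, 4, 5, 7, 9, 10, 11).

Steps most likely to fail

Step 9. The vinylketene may be lost by dimerisation, by acylating the product phenol or by a 1,5-hydrogen shift before the ynol ether intercepts it, or the cascade may stall before the second ring opening. The fallback sets out from 6 and 4 and comes back to the route at 30; it makes the methylene bridge by the classical alkylation of one acylphloroglucinol by the ortho-quinone methide of the other. Aldehyde 6 would be converted by reductive amination (Me2NH, NaBH(OAc)3, ClCH2CH2Cl) into the Mannich base 1-{3-[(dimethylamino)methyl]-2,4-dihydroxy-6-methoxy-5-methylphenyl}-2-methylpropan-1-one F1. Aldehyde 4 would be acylated with 28 under the conditions of step 3 to give 2,6-dihydroxy-4-methoxy-3-methyl-5-(3-methylbutanoyl)benzaldehyde F2. Its formyl group, having directed the O-methylation, would then be removed by Tsuji–Wilkinson decarbonylation (RhCl(PPh3)3, xylene, reflux) to give 1-(4,6-dihydroxy-2-methoxy-3-methylphenyl)-3-methylbutan-1-one F3. Heating F1 with F3 in dioxane should expel dimethylamine, and the quinone methide should be trapped at the single free ring carbon of F3 to give 30 directly.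

Step 7. Under amine conditions the aldoketene may dimerise or acylate the acidic cyclobutenone faster than the thermally sensitive ynol ether adds to it. The fallback sets out from 7 and comes back at 19; it generates the same ketene 18 slowly and without base by Wolff rearrangement. Aldehyde 7 would undergo van Leusen reductive cyanation (TosMIC, t-BuOK, DME, then MeOH, reflux) to 2-Ar-acetonitrile F4. Hydrolysis (KOH, aqueous EtOH, reflux) would give 2-Ar-acetic acid F5. Its acid chloride ((COCl)2, cat. DMF) with TMSCHN2 would give 1-diazo-3-Ar-propan-2-one F6. Irradiation of F6 (Pyrex-filtered mercury lamp, CH2Cl2, 0 °C) in the presence of excess 16 should give 18 and then 19.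

Step 10. The Lewis acid may cleave benzyl ethers, with benzyl cations alkylating the free ring carbon, or the phenol may be acylated on oxygen instead of the ring on carbon. The fallback sets out from 27 and comes back at 29; it builds the ketone without a strong Lewis acid. Vilsmeier–Haack formylation (POCl3, DMF, 0 °C to rt, then H2O) should give 2-(benzyloxy)-3-(Ar-methyl)-4-hydroxy-6-methoxy-5-methylbenzaldehyde F7. Excess isobutylmagnesium bromide (THF, -78 to 0 °C) should add to this aldehyde and not to the doubly ortho-substituted ring B ketone, giving racemic 1-[2-(benzyloxy)-3-(Ar-methyl)-4-hydroxy-6-methoxy-5-methylphenyl]-3-methylbutan-1-ol F8. Benzylic oxidation (MnO2, CH2Cl2, rt) would then give 29.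

Further compounds
F1 | step 9 | 1-{3-[(dimethylamino)methyl]-2,4-dihydroxy-6-methoxy-5-methylphenyl}-2-methylpropan-1-one | CN(C)Cc1c(O)c(C)c(OC)c(C(=O)C(C)C)c1O
F2 | step 9 | 2,6-dihydroxy-4-methoxy-3-methyl-5-(3-methylbutanoyl)benzaldehyde | O=Cc1c(O)c(C)c(OC)c(C(=O)CC(C)C)c1O
F3 | step 9 | 1-(4,6-dihydroxy-2-methoxy-3-methylphenyl)-3-methylbutan-1-one | CC(C)CC(=O)c1c(O)cc(O)c(C)c1OC
F4 | step 7 | 2-[2,6-bis(benzyloxy)-4-methoxy-3-methyl-5-(2-methylpropanoyl)phenyl]acetonitrile | N#CCc1c(OCc2ccccc2)c(C)c(OC)c(C(=O)C(C)C)c1OCc1ccccc1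
F5 | step 7 | 2-[2,6-bis(benzyloxy)-4-methoxy-3-methyl-5-(2-methylpropanoyl)phenyl]acetic acid | OC(=O)Cc1c(OCc2ccccc2)c(C)c(OC)c(C(=O)C(C)C)c1OCc1ccccc1
F6 | step 7 | 1-diazo-3-[2,6-bis(benzyloxy)-4-methoxy-3-methyl-5-(2-methylpropanoyl)phenyl]propan-2-one | [N-]=[N+]=CC(=O)Cc1c(OCc2ccccc2)c(C)c(OC)c(C(=O)C(C)C)c1OCc1ccccc1
F7 | step 10 | 2-(benzyloxy)-3-{[2,6-bis(benzyloxy)-4-methoxy-3-methyl-5-(2-methylpropanoyl)phenyl]methyl}-4-hydroxy-6-methoxy-5-methylbenzaldehyde | COc1c(C=O)c(OCc2ccccc2)c(Cc2c(OCc3ccccc3)c(C)c(OC)c(C(=O)C(C)C)c2OCc2ccccc2)c(O)c1C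
F8 | step 10 | racemic 1-[2-(benzyloxy)-3-{[2,6-bis(benzyloxy)-4-methoxy-3-methyl-5-(2-methylpropanoyl)phenyl]methyl}-4-hydroxy-6-methoxy-5-methylphenyl]-3-methylbutan-1-ol | COc1c(C(O)CC(C)C)c(OCc2ccccc2)c(Cc2c(OCc3ccccc3)c(C)c(OC)c(C(=O)C(C)C)c2OCc2ccccc2)c(O)c1C
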